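**Retrosynthetic overview**

1. Endgame: the hydroxy-methoxy-quinone comes from a 2,3,5,6-tetramethoxyphenyl group (CAN, then selective saponification), the exocyclic C4=CH2 from a C4 ketone (Wittig), and the benzylic CH2 from a C9 aldehyde (aryllithium addition, Barton–McCombie).
2. Key disconnection: the C5–C10 and C8–C9 bonds of the cis-decalin, by an intramolecular Diels–Alder reaction of an acyclic triene; both rings form in this step (ring A through C5–C10 as the tether ring, ring B as the new cyclohexene).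
3. Enabling feature: ring B (C5–C6–C7–C8–C9–C10) carries all four stereocentres on adjacent carbons, with C5-CH3, C10-H, C9-CH2Ar and C8-CH3 on one face. This is the endo adduct of a diene C5=C6–C7=C8 (tether on the inside of C5, methyls outside) with an (E)-2-methyl-enal C9=C10. The C1–C4 chain of ring A is the tether, and C4 carries a silyl ether stereocentre that directs the facial selectivity and is later erased as the methylene carbon.
4. Triene from hex-5-enoyl chloride: ynone, asymmetric transfer hydrogenation (the only source of chirality), anti-carbomagnesiation/iodination to the (Z)-vinyl iodide, cross-metathesis with methacrolein, Suzuki coupling with (E)-propenylboronic acid.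

Key step: step 8

Remarks on the chemistry:
- Terpenoid numbering is used in the text: C4 carries the exocyclic methylene, C5 is the quaternary ring-fusion carbon, C10 the ring-fusion CH, C9 the quaternary carbon with the benzylic CH2, C8 the CH(CH3) carbon.
- The target is taken exactly as drawn: cis-fused decalin (C5-CH3 cis to C10-H), C9-CH2Ar cis to C10-H and to C8-CH3.
- The carbinol carbon made in step 10 is expected as a mixture of epimers and is removed in step 12; it is left undefined in the SMILES of 17–19.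
- Hex-5-enoyl chloride is assumed to be purchased; it is otherwise made from hex-5-enoic acid and oxalyl chloride.

**Route**

Step 1
Reactants: 1 hex-5-enoyl chloride; 2 ethynyltrimethylsilane
Product: 3 1-(trimethylsilyl)oct-7-en-1-yn-3-one
Conditions: PdCl2(PPh3)2 (2 mol %), CuI (4 mol %), Et3N (1.2 equiv), THF, rt
Reagents that add atoms: none
Why: Acyl Sonogashira coupling of an acid chloride with a terminal alkyne should give the ynone directly, the remote terminal alkene being inert.

Step 2
Reactants: 3 1-(trimethylsilyl)oct-7-en-1-yn-3-one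
Product: 4 (3R)-1-(trimethylsilyl)oct-7-en-1-yn-3-ol
Conditions: Ru[(R,R)-TsDPEN](p-cymene) (1 mol %), i-PrOH, rt
Reagents that add atoms: none
Why: Noyori–Ikariya asymmetric transfer hydrogenation of an alkynyl ketone, in which the alkynyl group takes the place of the aryl group of the usual model, so the (R,R)-catalyst should deliver the (R)-propargylic alcohol that later becomes the C4 control element.

Step 3
Reactants: 4 (3R)-1-(trimethylsilyl)oct-7-en-1-yn-3-ol
Product: 5 (3R)-oct-7-en-1-yn-3-ol
Conditions: K2CO3 (cat.), MeOH, rt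
Reagents that add atoms: none
Why: Base-catalysed methanolysis of the alkynyl–silicon bond (protodesilylation) frees the terminal alkyne without touching the carbinol centre.

Step 4
Reactants: 5 (3R)-oct-7-en-1-yn-3-ol
Product: 7 (1Z,3R)-1-iodo-2-methylocta-1,7-dien-3-ol, via cyclic alkenylmagnesium alkoxide 6 (not isolated)
Conditions: MeMgBr (3.5 equiv), CuI (0.2 equiv), THF, −10 °C → rt; then I2, −78 → 0 °C
Reagents that add atoms: methylmagnesium bromide, C[Mg]Br; iodine, II
Why: Copper-catalysed, alkoxide-directed anti-carbomagnesiation of a propargylic alcohol puts the methyl on the alkyne carbon next to the carbinol and magnesium on the terminal carbon cis to the alkoxide (five-membered chelate), and iodinolysis with retention should give the (Z)-iodoalkene that fixes the "tether inside" geometry of the future diene.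

Step 5
Reactants: 7 (1Z,3R)-1-iodo-2-methylocta-1,7-dien-3-ol
Product: 8 tert-butyl{[(1Z,3R)-1-iodo-2-methylocta-1,7-dien-3-yl]oxy}dimethylsilane
Conditions: TBSCl, imidazole, DMF, rt
Reagents that add atoms: tert-butyldimethylsilyl chloride, CC(C)(C)[Si](C)(C)Cl
Why: Standard silylation of a secondary allylic alcohol gives a weakly Lewis-basic ether that survives the later organometallic, Lewis-acid and radical steps.

Step 6
Reactants: 8 tert-butyl{[(1Z,3R)-1-iodo-2-methylocta-1,7-dien-3-yl]oxy}dimethylsilane; 9 methacrolein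
Product: 10 (2E,7R,8Z)-7-{[tert-butyl(dimethyl)silyl]oxy}-9-iodo-2,8-dimethylnona-2,8-dienal
Conditions: Hoveyda–Grubbs II (5 mol %), 9 (5 equiv), CH2Cl2, 40 °C
Reagents that add atoms: none
Why: Olefin cross-metathesis of a terminal alkene with a 1,1-disubstituted enal should give the (E)-2-methyl-2-enal under thermodynamic control, while the trisubstituted vinyl iodide does not enter the catalytic cycle.

Step 7
Reactants: 10 (2E,7R,8Z)-7-{[tert-butyl(dimethyl)silyl]oxy}-9-iodo-2,8-dimethylnona-2,8-dienal; 11 (E)-prop-1-en-1-ylboronic acid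
Product: 12 (2E,7R,8Z,10E)-7-{[tert-butyl(dimethyl)silyl]oxy}-2,8-dimethyldodeca-2,8,10-trienal
Conditions: Pd(dppf)Cl2 (5 mol %), K3PO4 (3 equiv), THF/H2O, rt; product kept cold and used at once
Reagents that add atoms: none
Why: Suzuki–Miyaura coupling proceeds with retention at both alkenyl partners, so the (8Z,10E)-diene geometry follows from the vinyl iodide and the boronic acid, and the mild base leaves the enal intact.

Step 8
Reactants: 12 (2E,7R,8Z,10E)-7-{[tert-butyl(dimethyl)silyl]oxy}-2,8-dimethyldodeca-2,8,10-trienal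
Product: 13 (1R,2R,4aR,5R,8aR)-5-{[tert-butyl(dimethyl)silyl]oxy}-1,2,4a-trimethyl-1,2,4a,5,6,7,8,8a-octahydronaphthalene-1-carbaldehyde
Conditions: Me2AlCl (1.1 equiv), CH2Cl2, −78 → −20 °C; aq. Rochelle salt
Reagents that add atoms: none
Why: Me2AlCl binds the aldehyde and lowers the LUMO of the (E)-2-methyl-enal, which adds across the C5=C6–C7=C8 diene in an asynchronous concerted [4+2] cycloaddition; the closest known reaction type is the Lewis-acid-promoted type 1 intramolecular Diels–Alder reaction of deca-1,7,9-trienals with a (Z)-configured, tether-bearing diene, which gives cis-fused bicycles. Ring A (C5–C4–C3–C2–C1–C10) closes through the C5–C10 bond as the six-membered ring that contains the four-carbon tether (diene terminus to the β-carbon of the enal), and ring B (C5–C6–C7–C8–C9–C10) is the new cyclohexene completed by the C8–C9 bond. Because the tether occupies the inside (Z) position at C5, it can reach C10 only through the cis-fused transition state, which sets C5-CH3 cis to C10-H; with the (E)-enal this same transition state places the formyl group endo, so C9-CHO ends cis to C10-H (suprafacial addition) and cis to the two outside methyl groups at C5 and C8, C8 being fixed by the (E)-propenyl terminus. The absolute sense comes from the C4 silyloxy centre: allylic 1,3-strain against C7-H and C8-H holds the C4–H bond in the diene plane on the inside, so the tether delivers the dienophile to one diene face only with the OTBS group anti to the forming C5–C10 bond, and the (R)-ether should therefore give the array that becomes 5R,8R,9R,10S in the target. The step needs cis ring fusion, endo-formyl selectivity and π-facial selectivity, secured by the Z diene geometry, by the E enal geometry together with the tether constraint, and by allylic strain at C4; the low temperature is chosen to suppress the [1,5]-hydrogen shift open to a (Z)-diene with an allylic C–H and to limit ionisation of the dienylic silyl ether.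

Step 9
Reactants: 13 (1R,2R,4aR,5R,8aR)-5-{[tert-butyl(dimethyl)silyl]oxy}-1,2,4a-trimethyl-1,2,4a,5,6,7,8,8a-octahydronaphthalene-1-carbaldehyde
Product: 14 (1R,2R,4aR,5R,8aR)-5-{[tert-butyl(dimethyl)silyl]oxy}-1,2,4a-trimethyldecahydronaphthalene-1-carbaldehyde
Conditions: H2 (1 atm), 10 % Pd/C, EtOAc, rt
Reagents that add atoms: none
Why: Heterogeneous hydrogenation of the only C=C bond (cis-disubstituted ring alkene) creates no stereocentre and is done now so that the later exocyclic methylene never competes; the non-enolisable neopentyl aldehyde should survive.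

Step 10
Reactants: 14 (1R,2R,4aR,5R,8aR)-5-{[tert-butyl(dimethyl)silyl]oxy}-1,2,4a-trimethyldecahydronaphthalene-1-carbaldehyde; 15 1,2,4,5-tetramethoxybenzene
Product: 17 [(1R,2R,4aR,5R,8aR)-5-{[tert-butyl(dimethyl)silyl]oxy}-1,2,4a-trimethyldecahydronaphthalen-1-yl](2,3,5,6-tetramethoxyphenyl)methanol, via 2,3,5,6-tetramethoxyphenyllithium 16 (not isolated)
Conditions: 15, n-BuLi, THF, 0 °C → rt; then 14, −78 → 0 °C; H2O
Reagents that add atoms: none
Why: Directed ortho-lithiation of 15 at the C–H flanked by two methoxy groups, followed by 1,2-addition of the aryllithium to the non-enolisable aldehyde; the new carbinol centre is removed in step 12, so its configuration does not matter.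

Step 11
Reactants: 17 [(1R,2R,4aR,5R,8aR)-5-{[tert-butyl(dimethyl)silyl]oxy}-1,2,4a-trimethyldecahydronaphthalen-1-yl](2,3,5,6-tetramethoxyphenyl)methanol
Product: 19 O-{[(1R,2R,4aR,5R,8aR)-5-{[tert-butyl(dimethyl)silyl]oxy}-1,2,4a-trimethyldecahydronaphthalen-1-yl](2,3,5,6-tetramethoxyphenyl)methyl} S-methyl carbonodithioate, via sodium xanthate salt 18 (not isolated)
Conditions: NaH, imidazole (cat.), THF, 0 °C → rt; CS2; then MeI
Reagents that add atoms: carbon disulfide, S=C=S; iodomethane, CI
Why: Xanthate formation (first stage of the Barton–McCombie deoxygenation); the carbinol has no β-hydrogen on the quaternary C9 side, so Chugaev elimination is not possible.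

Step 12
Reactants: 19 O-{[(1R,2R,4aR,5R,8aR)-5-{[tert-butyl(dimethyl)silyl]oxy}-1,2,4a-trimethyldecahydronaphthalen-1-yl](2,3,5,6-tetramethoxyphenyl)methyl} S-methyl carbonodithioate
Product: 20 tert-butyl(dimethyl){[(1R,4aS,5R,6R,8aR)-5,6,8a-trimethyl-5-[(2,3,5,6-tetramethoxyphenyl)methyl]decahydronaphthalen-1-yl]oxy}silane
Conditions: n-Bu3SnH, AIBN (cat.), toluene, 100 °C
Reagents that add atoms: none
Why: Barton–McCombie radical deoxygenation through a stabilised benzylic radical that is reduced by the stannane; there is no alkene left for it to cyclise onto.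

Step 13
Reactants: 20 tert-butyl(dimethyl){[(1R,4aS,5R,6R,8aR)-5,6,8a-trimethyl-5-[(2,3,5,6-tetramethoxyphenyl)methyl]decahydronaphthalen-1-yl]oxy}silane
Product: 21 (1R,4aS,5R,6R,8aR)-5,6,8a-trimethyl-5-[(2,3,5,6-tetramethoxyphenyl)methyl]decahydronaphthalen-1-ol
Conditions: TBAF, THF, 50 °C; H2O
Reagents that add atoms: none
Why: Fluoride-mediated desilylation; warming is planned because the ether sits next to the quaternary C5.

Step 14
Reactants: 21 (1R,4aS,5R,6R,8aR)-5,6,8a-trimethyl-5-[(2,3,5,6-tetramethoxyphenyl)methyl]decahydronaphthalen-1-ol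
Product: 22 (4aS,5R,6R,8aR)-5,6,8a-trimethyl-5-[(2,3,5,6-tetramethoxyphenyl)methyl]octahydronaphthalen-1(2H)-one
Conditions: Dess–Martin periodinane, CH2Cl2, rt
Reagents that add atoms: none
Why: Dess–Martin oxidation erases the C4 control centre; the only α-stereocentre, C5, is quaternary and cannot epimerise.

Step 15
Reactants: 22 (4aS,5R,6R,8aR)-5,6,8a-trimethyl-5-[(2,3,5,6-tetramethoxyphenyl)methyl]octahydronaphthalen-1(2H)-one
Product: 23 1,2,4,5-tetramethoxy-3-{[(1R,2R,4aR,8aS)-1,2,4a-trimethyl-5-methylidenedecahydronaphthalen-1-yl]methyl}benzene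
Conditions: Ph3PCH3Br, KOt-Bu, toluene, 0 → 80 °C
Reagents that add atoms: methylenetriphenylphosphorane (made in the flask from methyltriphenylphosphonium bromide), C=P(c1ccccc1)(c1ccccc1)c1ccccc1
Why: Wittig methylenation with excess ylide and heat should convert the hindered ketone next to the quaternary C5 into the exocyclic C4=CH2 without touching any stereocentre.

Step 16
Reactants: 23 1,2,4,5-tetramethoxy-3-{[(1R,2R,4aR,8aS)-1,2,4a-trimethyl-5-methylidenedecahydronaphthalen-1-yl]methyl}benzene
Product: 24 2,5-dimethoxy-3-{[(1R,2R,4aR,8aS)-1,2,4a-trimethyl-5-methylidenedecahydronaphthalen-1-yl]methyl}cyclohexa-2,5-diene-1,4-dione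
Conditions: (NH4)2Ce(NO3)6 (2.5 equiv), MeCN/H2O, 0 °C
Reagents that add atoms: water, O
Why: CAN oxidative demethylation of a para-dimethoxy pair gives the quinone; the arene is symmetric about the alkyl axis, so either para pair should lead to the same 2,5-dimethoxy-3-alkylquinone, and the isolated 1,1-disubstituted alkene is not expected to be oxidised under these conditions.

Step 17
Reactants: 24 2,5-dimethoxy-3-{[(1R,2R,4aR,8aS)-1,2,4a-trimethyl-5-methylidenedecahydronaphthalen-1-yl]methyl}cyclohexa-2,5-diene-1,4-dione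
Product: 25 2-hydroxy-5-methoxy-3-{[(1R,2R,4aR,8aS)-1,2,4a-trimethyl-5-methylidenedecahydronaphthalen-1-yl]methyl}cyclohexa-2,5-diene-1,4-dione
Conditions: KOH, MeOH/H2O, rt; then aq. HCl
Reagents that add atoms: potassium hydroxide, [K+].[OH-]
Why: Addition–elimination of hydroxide at a vinylogous ester carbon (selective saponification of 3-alkyl-2,5-dimethoxybenzoquinones); the methoxy group flanked by the alkyl substituent and a carbonyl is twisted out of conjugation and should be the one displaced, and the resulting hydroxyquinone anion resists a second substitution.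

**Compound list**

1 | hex-5-enoyl chloride | C=CCCCC(=O)Cl | starting material
2 | ethynyltrimethylsilane | C#C[Si](C)(C)C | starting material
3 | 1-(trimethylsilyl)oct-7-en-1-yn-3-one | C=CCCCC(=O)C#C[Si](C)(C)C | intermediate
4 | (3R)-1-(trimethylsilyl)oct-7-en-1-yn-3-ol | C=CCCC[C@@H](O)C#C[Si](C)(C)C | intermediate
5 | (3R)-oct-7-en-1-yn-3-ol | C=CCCC[C@@H](O)C#C | intermediate
6 | (5R)-4-methyl-5-(pent-4-en-1-yl)-2,5-dihydro-1,2-oxamagnesole (cyclic alkenylmagnesium alkoxide, not isolated) | C=CCCC[C@H]1O[Mg]C=C1C | intermediate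
7 | (1Z,3R)-1-iodo-2-methylocta-1,7-dien-3-ol | C=CCCC[C@@H](O)/C(C)=C\I | intermediate
8 | tert-butyl{[(1Z,3R)-1-iodo-2-methylocta-1,7-dien-3-yl]oxy}dimethylsilane | C=CCCC[C@@H](O[Si](C)(C)C(C)(C)C)/C(C)=C\I | intermediate
9 | methacrolein (2-methylprop-2-enal) | C=C(C)C=O | starting material
10 | (2E,7R,8Z)-7-{[tert-butyl(dimethyl)silyl]oxy}-9-iodo-2,8-dimethylnona-2,8-dienal | O=C/C(C)=C/CCC[C@@H](O[Si](C)(C)C(C)(C)C)/C(C)=C\I | intermediate
11 | (E)-prop-1-en-1-ylboronic acid | C/C=C/B(O)O | starting material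
12 | (2E,7R,8Z,10E)-7-{[tert-butyl(dimethyl)silyl]oxy}-2,8-dimethyldodeca-2,8,10-trienal | O=C/C(C)=C/CCC[C@@H](O[Si](C)(C)C(C)(C)C)/C(C)=C\C=C\C | intermediate
13 | (1R,2R,4aR,5R,8aR)-5-{[tert-butyl(dimethyl)silyl]oxy}-1,2,4a-trimethyl-1,2,4a,5,6,7,8,8a-octahydronaphthalene-1-carbaldehyde | CC(C)(C)[Si](C)(C)O[C@@H]1CCC[C@H]2[C@](C)(C=O)[C@H](C)C=C[C@@]12C | intermediate
14 | (1R,2R,4aR,5R,8aR)-5-{[tert-butyl(dimethyl)silyl]oxy}-1,2,4a-trimethyldecahydronaphthalene-1-carbaldehyde | CC(C)(C)[Si](C)(C)O[C@@H]1CCC[C@H]2[C@](C)(C=O)[C@H](C)CC[C@@]12C | intermediate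
15 | 1,2,4,5-tetramethoxybenzene | COc1cc(OC)c(OC)cc1OC | starting material
16 | 2,3,5,6-tetramethoxyphenyllithium (not isolated) | [Li]c1c(OC)c(OC)cc(OC)c1OC | intermediate
17 | [(1R,2R,4aR,5R,8aR)-5-{[tert-butyl(dimethyl)silyl]oxy}-1,2,4a-trimethyldecahydronaphthalen-1-yl](2,3,5,6-tetramethoxyphenyl)methanol (carbinol epimers) | CC(C)(C)[Si](C)(C)O[C@@H]1CCC[C@H]2[C@](C)(C(O)c3c(OC)c(OC)cc(OC)c3OC)[C@H](C)CC[C@@]12C | intermediate
18 | sodium O-{[(1R,2R,4aR,5R,8aR)-5-{[tert-butyl(dimethyl)silyl]oxy}-1,2,4a-trimethyldecahydronaphthalen-1-yl](2,3,5,6-tetramethoxyphenyl)methyl} carbonodithioate (not isolated) | CC(C)(C)[Si](C)(C)O[C@@H]1CCC[C@H]2[C@](C)(C(OC(=S)[S-])c3c(OC)c(OC)cc(OC)c3OC)[C@H](C)CC[C@@]12C.[Na+] | intermediate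
19 | O-{[(1R,2R,4aR,5R,8aR)-5-{[tert-butyl(dimethyl)silyl]oxy}-1,2,4a-trimethyldecahydronaphthalen-1-yl](2,3,5,6-tetramethoxyphenyl)methyl} S-methyl carbonodithioate | CC(C)(C)[Si](C)(C)O[C@@H]1CCC[C@H]2[C@](C)(C(OC(=S)SC)c3c(OC)c(OC)cc(OC)c3OC)[C@H](C)CC[C@@]12C | intermediate
20 | tert-butyl(dimethyl){[(1R,4aS,5R,6R,8aR)-5,6,8a-trimethyl-5-[(2,3,5,6-tetramethoxyphenyl)methyl]decahydronaphthalen-1-yl]oxy}silane | CC(C)(C)[Si](C)(C)O[C@@H]1CCC[C@H]2[C@](C)(Cc3c(OC)c(OC)cc(OC)c3OC)[C@H](C)CC[C@@]12C | intermediate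
21 | (1R,4aS,5R,6R,8aR)-5,6,8a-trimethyl-5-[(2,3,5,6-tetramethoxyphenyl)methyl]decahydronaphthalen-1-ol | O[C@@H]1CCC[C@H]2[C@](C)(Cc3c(OC)c(OC)cc(OC)c3OC)[C@H](C)CC[C@@]12C | intermediate
22 | (4aS,5R,6R,8aR)-5,6,8a-trimethyl-5-[(2,3,5,6-tetramethoxyphenyl)methyl]octahydronaphthalen-1(2H)-one | O=C1CCC[C@H]2[C@](C)(Cc3c(OC)c(OC)cc(OC)c3OC)[C@H](C)CC[C@@]12C | intermediate
23 | 1,2,4,5-tetramethoxy-3-{[(1R,2R,4aR,8aS)-1,2,4a-trimethyl-5-methylidenedecahydronaphthalen-1-yl]methyl}benzene | C=C1CCC[C@H]2[C@](C)(Cc3c(OC)c(OC)cc(OC)c3OC)[C@H](C)CC[C@@]12C | intermediate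
24 | 2,5-dimethoxy-3-{[(1R,2R,4aR,8aS)-1,2,4a-trimethyl-5-methylidenedecahydronaphthalen-1-yl]methyl}cyclohexa-2,5-diene-1,4-dione | C=C1CCC[C@H]2[C@](C)(CC3=C(OC)C(=O)C=C(OC)C3=O)[C@H](C)CC[C@@]12C | intermediate
25 | 2-hydroxy-5-methoxy-3-{[(1R,2R,4aR,8aS)-1,2,4a-trimethyl-5-methylidenedecahydronaphthalen-1-yl]methyl}cyclohexa-2,5-diene-1,4-dione (CID71726091) | C=C1CCC[C@H]2[C@](C)(CC3=C(O)C(=O)C=C(OC)C3=O)[C@H](C)CC[C@@]12C | target

**Totals and risks**

Total step count: 17. Longest linear sequence: 17 steps (from hex-5-enoyl chloride 1).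

Steps most likely to fail:

1. Step 8 (intramolecular Diels–Alder). The aluminium Lewis acid may ionise the dienylic C4 silyl ether, which would destroy the control element and start oligomerisation. The cycloaddition may also be too slow at low temperature, because the inside substituent destabilises the s-cis diene and both new bonds end at quaternary carbons; on warming, the [1,5]-hydrogen shift of the (Z)-diene could then take over. The fallback sets out from 8 and comes back at 13; it gives up setting C9 in the cycloaddition and uses a less substituted, more reactive dienophile without a Lewis acid. Cross-metathesis of 8 with acrolein (Hoveyda–Grubbs II) should give (2E,7R,8Z)-7-{[tert-butyl(dimethyl)silyl]oxy}-9-iodo-8-methylnona-2,8-dienal F1. Suzuki coupling with 11 then gives (2E,7R,8Z,10E)-7-{[tert-butyl(dimethyl)silyl]oxy}-8-methyldodeca-2,8,10-trienal F2. Its 1,2-disubstituted (E)-enal is cyclised by iminium catalysis with a chiral imidazolidinone salt matched to the C4 centre, or simply by heating in toluene, through the same Z-diene cis-fused endo mode, to (1R,2R,4aR,5R,8aS)-5-{[tert-butyl(dimethyl)silyl]oxy}-2,4a-dimethyl-1,2,4a,5,6,7,8,8a-octahydronaphthalene-1-carbaldehyde F3. Deprotonation to the exocyclic potassium enolate (KHMDS, THF, −78 °C) and C-methylation with iodomethane should then give 13, the methyl group being expected to enter from the face opposite the C5 and C8 methyl groups.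

2. Step 10 (aryllithium addition). A di-ortho-substituted aryllithium may add only slowly to a neopentyl aldehyde on a quaternary carbon, leaving room for single-electron reduction of the aldehyde or recovery of starting material. The fallback sets out from 12 and comes back at 17; it forms the aryl–carbon bond on the unhindered acyclic enal before the ring system exists. Aryllithium 16 should add 1,2 to enal 12 to give (2E,7R,8Z,10E)-7-{[tert-butyl(dimethyl)silyl]oxy}-2,8-dimethyl-1-(2,3,5,6-tetramethoxyphenyl)dodeca-2,8,10-trien-1-ol F4. MnO2 oxidation gives (2E,7R,8Z,10E)-7-{[tert-butyl(dimethyl)silyl]oxy}-2,8-dimethyl-1-(2,3,5,6-tetramethoxyphenyl)dodeca-2,8,10-trien-1-one F5. The aryl enone is cyclised (Me2AlCl, CH2Cl2, low temperature) in the same cis-fused, acyl-endo mode to [(1R,2R,4aR,5R,8aR)-5-{[tert-butyl(dimethyl)silyl]oxy}-1,2,4a-trimethyl-1,2,4a,5,6,7,8,8a-octahydronaphthalen-1-yl](2,3,5,6-tetramethoxyphenyl)methanone F6. Hydrogenation (H2, Pd/C) gives [(1R,2R,4aR,5R,8aR)-5-{[tert-butyl(dimethyl)silyl]oxy}-1,2,4a-trimethyldecahydronaphthalen-1-yl](2,3,5,6-tetramethoxyphenyl)methanone F7, and LiAlH4 reduction of the ketone gives 17.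

3. Step 6 (cross-metathesis). The catalyst may die before full conversion, the terminal alkene may self-metathesise, or the E-selectivity may erode with this functionalised substrate. The fallback sets out from 8 and comes back at 10; it replaces metathesis by oxidative cleavage and carbonyl olefination. OsO4 (cat.)/NaIO4 with 2,6-lutidine in dioxane/H2O should cleave the monosubstituted alkene of 8 selectively (the iodoalkene is trisubstituted, hindered and electron-poor) to (5R,6Z)-5-{[tert-butyl(dimethyl)silyl]oxy}-7-iodo-6-methylhept-6-enal F8. Wittig reaction with 2-(triphenylphosphoranylidene)propanal (toluene, 80 °C) then gives 10 with E selectivity.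

Further compounds
F1 | step 8 | (2E,7R,8Z)-7-{[tert-butyl(dimethyl)silyl]oxy}-9-iodo-8-methylnona-2,8-dienal | O=C/C=C/CCC[C@@H](O[Si](C)(C)C(C)(C)C)/C(C)=C\I
F2 | step 8 | (2E,7R,8Z,10E)-7-{[tert-butyl(dimethyl)silyl]oxy}-8-methyldodeca-2,8,10-trienal | O=C/C=C/CCC[C@@H](O[Si](C)(C)C(C)(C)C)/C(C)=C\C=C\C
F3 | step 8 | (1R,2R,4aR,5R,8aS)-5-{[tert-butyl(dimethyl)silyl]oxy}-2,4a-dimethyl-1,2,4a,5,6,7,8,8a-octahydronaphthalene-1-carbaldehyde | CC(C)(C)[Si](C)(C)O[C@@H]1CCC[C@H]2[C@H](C=O)[C@H](C)C=C[C@@]12C
F4 | step 10 | (2E,7R,8Z,10E)-7-{[tert-butyl(dimethyl)silyl]oxy}-2,8-dimethyl-1-(2,3,5,6-tetramethoxyphenyl)dodeca-2,8,10-trien-1-ol | OC(/C(C)=C/CCC[C@@H](O[Si](C)(C)C(C)(C)C)/C(C)=C\C=C\C)c1c(OC)c(OC)cc(OC)c1OC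
F5 | step 10 | (2E,7R,8Z,10E)-7-{[tert-butyl(dimethyl)silyl]oxy}-2,8-dimethyl-1-(2,3,5,6-tetramethoxyphenyl)dodeca-2,8,10-trien-1-one | O=C(/C(C)=C/CCC[C@@H](O[Si](C)(C)C(C)(C)C)/C(C)=C\C=C\C)c1c(OC)c(OC)cc(OC)c1OC
F6 | step 10 | [(1R,2R,4aR,5R,8aR)-5-{[tert-butyl(dimethyl)silyl]oxy}-1,2,4a-trimethyl-1,2,4a,5,6,7,8,8a-octahydronaphthalen-1-yl](2,3,5,6-tetramethoxyphenyl)methanone | CC(C)(C)[Si](C)(C)O[C@@H]1CCC[C@H]2[C@](C)(C(=O)c3c(OC)c(OC)cc(OC)c3OC)[C@H](C)C=C[C@@]12C
F7 | step 10 | [(1R,2R,4aR,5R,8aR)-5-{[tert-butyl(dimethyl)silyl]oxy}-1,2,4a-trimethyldecahydronaphthalen-1-yl](2,3,5,6-tetramethoxyphenyl)methanone | CC(C)(C)[Si](C)(C)O[C@@H]1CCC[C@H]2[C@](C)(C(=O)c3c(OC)c(OC)cc(OC)c3OC)[C@H](C)CC[C@@]12C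
F8 | step 6 | (5R,6Z)-5-{[tert-butyl(dimethyl)silyl]oxy}-7-iodo-6-methylhept-6-enal | O=CCCC[C@@H](O[Si](C)(C)C(C)(C)C)/C(C)=C\I
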